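## Analysis of the target

Target 24 is a 2,2-dimethyl-2H-chromene in which a benzene ring is fused along the C4a–C8a bond to a 2H-pyran built from O1, C2 (bearing two methyl groups) and the C3=C4 double bond. The benzene ring is pentasubstituted, with OMe at C5, a (4-methoxyphenyl)acetyl group at C6, a free hydroxyl at C7 that is hydrogen-bonded to the ketone, hydrogen at C8 and the ring oxygen O1 on C8a. The molecule has no stereocentre and no stereogenic double bond, so the problem is one of regiochemistry only. The sensitive groups are the C3=C4 styrene-type olefin (acid, electrophilic oxidants), the CH2 between the ketone and the anisyl ring (enolisable, oxidisable) and the phenol. The difficulty is that three oxygens in a 1,3,5 relationship are present in three different states (ring ether, methyl ether, free phenol) with the acyl group and the pyran carbon C4 in a fixed relation to them, so that a start from a symmetrical trioxygenated benzene would need a chain of selections between nearly equivalent oxygens and ring positions (C6 against C8, linear against angular pyran fusion). The strategy rests on the pattern C5(O)–C6(C)–C7(O)–C8(H) next to the shared C4a–C8a edge. A vinylketene that already holds O1, C8a and C4a as a cyclic enol ether supplies C5 (its carbonyl carbon) and C8 (its CH), and a silyl ynol ether supplies C6 with its carbon substituent and C7 with its oxygen, so that the three oxygens come from three different functional groups and cannot be confused.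

## Retrosynthetic reasoning

**24 to 23 (O–Si at C7).** The last operation is removal of the silyl group from O7 of 23. The silyl ether is kept to the end because it is the marker that distinguishes O7 from O5, and it keeps the phenol out of the oxidation steps.

**23 to 22 (C3=C4).** The olefin of 23 is taken back to chroman 22. The ring synthesis uses the pyran as a cyclic enol ether and therefore gives the saturated ring, so the double bond has to be added afterwards. Dehydrogenation is well placed because hydride loss from C4 is assisted by the oxygens at C5, C7 and C8a, and the quaternary C2 stops the oxidation at the chromene.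

**22 to 21 (ketone to methylidene).** The ketone of 22 is masked in 21 as a 1,1-disubstituted alkene. An acyl group directly on the alkyne partner would reverse its polarisation and make it useless as a ketenophile, whereas the methylidene group is a spectator in the annulation. The oxidative cleavage has to come before the dehydrogenation, while the side-chain alkene is still the only olefin.

**21 to 20 (O–CH3 at C5).** The methyl group is removed from O5. In 20 the C5 hydroxyl is the only free OH, so the forward methylation needs no selectivity.

**20 to 9 and 15 (the benzene ring).** Four bonds are cut: C8–C8a, C5–C6, C7–C8 and C4a–C5. This leaves the dihydropyranyl diazoketone 9, which carries O1, C8a, C4a, C5 and C8, and the siloxyalkyne 15, which carries C6, C7, the silyl-protected O7 and the masked side chain. Cutting here rather than at a bond to a substituent turns all regiochemical questions into questions of connectivity within two small fragments. The forward reaction must generate vinylketene 16 from 9, join it to 15 with the oxygen-bearing alkyne carbon next to C8, and then open and reclose the four-membered intermediate 17 to the phenol.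

**9 to 7, 5, 4, 3 and 1.** The diazo group is traced to the methyl ketone 7 by diazo transfer. The bond between the pyran and the acetyl group is cut to give the lithiated enol ether 6, derived from the cyclic enol ether 5. Compound 5 comes from lactol 4 by dehydration, 4 from lactone 3 by partial reduction, and 3 from keto ester 1, where addition of a methyl nucleophile to the ketone sets the gem-dimethyl carbon C2.

**15 to 12, 11 and 10.** The O–C(sp) bond of 15 is cut to the lithium ynolate 14, which is reached by oxygen transfer to the lithium acetylide 13. The acetylide comes from dibromodiene 12, which is the one-carbon homologation product of enal 11. The methylidene group of 11 is introduced by α-methylenation of the commercial aldehyde 10. Generating the ynolate from an acetylide avoids exposing an unhindered acrylate-type acceptor to a carbenoid nucleophile.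

## Alternatives that were turned down

Alternative 1: Both bonds to the ketone carbon are cut. This leaves a complete chromene core as the aryl iodide methyl 6-iodo-5-methoxy-7-(methoxymethoxy)-2,2-dimethyl-2H-chromene-8-carboxylate A2, a one-carbon carbonyl source, and the benzyl nucleophile (4-methoxybenzyl)zinc chloride A3. The forward key step is a carbonylative cross-coupling of A2 and A3 under Pd(PPh3)4 (zerovalent palladium), which should give methyl 5-methoxy-7-(methoxymethoxy)-6-[2-(4-methoxyphenyl)acetyl]-2,2-dimethyl-2H-chromene-8-carboxylate A1.
- For it: it is convergent, the enolisable ketone appears late, the chromene olefin is present from the start (no dehydrogenation), and thermal palladium chemistry is easier to scale than photolysis. On these points it is as strong as or stronger than the chosen plan.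
- Against it: the real problem is only moved. A2 needs three differentiated oxygens, a regioselective pyran annulation, a blocking ester at C8 and an iodide at C6, each placed by selection between similar positions.
- Oxidative addition into the electron-rich iodide A2, flanked by two alkoxy groups, is slow. Carbonyl insertion must outrun direct benzyl transfer without insertion and homocoupling of A3.
- After the coupling, A1 still needs its C8 ester hydrolysed and decarboxylated and the acetal on O7 removed with acid next to an acid-sensitive chromene.
- Comparison: the step that leads to A1 forms two bonds and no ring. The chosen plan forms four bonds and the ring, and places every substituent by connectivity.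

Alternative 2: The pyran ring is cut at O1–C2 and C3–C4. This gives the hexasubstituted salicylaldehyde methyl 3-formyl-2,6-dihydroxy-4-methoxy-5-[2-(4-methoxyphenyl)acetyl]benzoate A5 and the alkenyl donor (2-methylprop-1-en-1-yl)boronic acid A6. In the forward step a secondary amine condenses with the formyl group of A5, the phenol-bound boronate formed from A6 delivers the alkenyl group to that carbon, loss of the amine gives a vinyl ortho-quinone methide, and oxa-6π closure gives methyl 7-hydroxy-5-methoxy-6-[2-(4-methoxyphenyl)acetyl]-2,2-dimethyl-2H-chromene-8-carboxylate A4.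
- For it: it forms the chromene with its olefin directly and under mild conditions, with the side chain already in place, and A6 is a simple reagent. On the pyran ring it is stronger than the chosen plan, which needs a separate dehydrogenation.
- Against it: A5 is a benzene with six different substituents, and making it is the whole problem. Formylation, acylation and carboxylation of a trioxygenated ring must each pick one of several similar positions.
- The two chelated phenols and three carbonyl groups of A5 lower the reactivity of the aldehyde/phenol pair, and the amine can also engage the enolisable benzyl ketone.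
- The C8 ester of A4 again has to be removed afterwards.
- Comparison: the chosen plan gives up the direct chromene closure that leads to A4, but builds the benzene ring with its substituents already ordered.

Alternative 3: The benzene ring is cut at C4a–C5 and C6–C7. The fragments are the ketene silyl acetal diene tert-butyl{[2-(6,6-dimethyl-5,6-dihydro-4H-pyran-2-yl)-1-methoxyethenyl]oxy}dimethylsilane A8 and the alkynyl ether ketone 4-methoxy-1-(4-methoxyphenyl)but-3-yn-2-one A9. A [4+2] cycloaddition of A8 and A9, elimination of the acetal methoxy group and loss of silicon give 1-(7-hydroxy-5-methoxy-2,2-dimethylchroman-6-yl)-2-(4-methoxyphenyl)ethan-1-one A7.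
- For it: it is the closest relative of the chosen plan. It is also a two-fragment ring synthesis on a preformed dihydropyran, it is thermal, and it delivers the C5 methyl ether and the ketone at their final oxidation level. A7 is only one dehydrogenation away from 24, so on step count after the annulation it is stronger.
- Against it: A9 is a push–pull alkyne. Its methoxy group donates into the ynone and lowers the dienophilicity, it is hydrolytically fragile, and its acidic benzylic CH2 can quench the diene by proton or silyl transfer.
- A8 is a triply oxygenated, moisture-sensitive ketene acetal that must react through an s-cis conformation involving the ring enol ether.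
- The aromatisation to A7 must expel the methoxy group and not the silyloxy group from the C7 ketal carbon. The differentiation of O5 and O7 therefore depends on a kinetic preference, not on structure.
- Comparison: the chosen plan pays three functional-group steps (methylation, alkene cleavage, desilylation). In return it uses an intrinsically matched electrophile/nucleophile pair (ketene and silyl ynol ether) and leaves O5 and O7 in different states by mechanism.

Key step: step 9

## Route

Remark on the chemistry: the target is achiral. Compounds 4, 17 and 19 each carry one stereocentre that is formed racemic and is destroyed in a later event, so no stereocontrol is needed. Aldehyde 10 and keto ester 1 are taken as commercial.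

Step 1
Reactants: 1 methyl 5-oxohexanoate
Product: 3 6,6-dimethyltetrahydro-2H-pyran-2-one, via hydroxy ester 2 (not isolated)
Conditions: MeMgBr (1.05 equiv), THF, −78 to −20 °C; 1 M HCl; then TsOH (cat.), CH2Cl2, rt
Reagents that add atoms: methylmagnesium bromide, C[Mg]Br
Why: At low temperature the Grignard reagent adds to the ketone much faster than to the methyl ester, and the tertiary alcohol 2 closes to the six-membered lactone under acid catalysis with loss of methanol (chemoselective 1,2-addition, then lactonisation); the gem-dimethyl group favours ring closure.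

Step 2
Reactants: 3 6,6-dimethyltetrahydro-2H-pyran-2-one
Product: 4 6,6-dimethyltetrahydro-2H-pyran-2-ol (racemic lactol)
Conditions: i-Bu2AlH (1.1 equiv), CH2Cl2, −78 °C; aq. potassium sodium tartrate
Reagents that add atoms: none
Why: Partial reduction of a lactone with i-Bu2AlH at −78 °C should stop at the aluminium hemiacetal, which gives the lactol on work-up; the new stereocentre is racemic and is removed in step 3.

Step 3
Reactants: 4 6,6-dimethyltetrahydro-2H-pyran-2-ol
Product: 5 2,2-dimethyl-3,4-dihydro-2H-pyran
Conditions: MsCl (1.2 equiv), Et3N (3 equiv), CH2Cl2, 0 °C to reflux; distillation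
Reagents that add atoms: none
Why: Sulfonylation of the anomeric hydroxyl gives a species that ionises to the ring oxocarbenium ion, and loss of the C3 proton to the amine gives the cyclic enol ether (the lactol dehydration used to make glycals); the volatile product is isolated by distillation.

Step 4
Reactants: 5 2,2-dimethyl-3,4-dihydro-2H-pyran
Product: 7 1-(6,6-dimethyl-5,6-dihydro-4H-pyran-2-yl)ethan-1-one, via lithiated enol ether 6 (not isolated)
Conditions: t-BuLi (1.2 equiv), THF/pentane, −78 to 0 °C; then MeC(O)N(OMe)Me, −78 to 0 °C; H2O
Reagents that add atoms: tert-butyllithium, [Li]C(C)(C)C (lithium in 6 only); N-methoxy-N-methylacetamide, CC(=O)N(C)OC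
Why: The vinylic C–H next to the ring oxygen is the most acidic position and is removed by t-BuLi (α-metalation of a cyclic enol ether); acylation with the Weinreb amide stops at the chelated tetrahedral adduct, so neither over-addition nor enolisation of the product by the vinyllithium is expected (Weinreb ketone synthesis).

Step 5
Reactants: 7 1-(6,6-dimethyl-5,6-dihydro-4H-pyran-2-yl)ethan-1-one
Product: 9 2-diazo-1-(6,6-dimethyl-5,6-dihydro-4H-pyran-2-yl)ethan-1-one, via trifluoroacetyl diketone 8 (not isolated)
Conditions: LiN(SiMe3)2 (1.1 equiv), THF, −78 °C; CF3CO2CH2CF3 (1.2 equiv); cold 5% HCl; then MsN3 (1.5 equiv), Et3N (1.5 equiv), H2O (1 equiv), MeCN, rt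
Reagents that add atoms: 2,2,2-trifluoroethyl trifluoroacetate, FC(F)(F)COC(=O)C(F)(F)F (atoms in 8 only); methanesulfonyl azide, CS(=O)(=O)N=[N+]=[N-]
Why: Kinetic deprotonation at the methyl group and Claisen trifluoroacetylation activate that carbon, and the sulfonyl azide then transfers the diazo group with loss of the trifluoroacetyl group (detrifluoroacetylative diazo transfer, the standard route to diazomethyl ketones of α,β-unsaturated systems); the acyl-substituted enol ether is deactivated towards the brief acid wash.

Step 6
Reactants: 10 3-(4-methoxyphenyl)propanal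
Product: 11 2-(4-methoxybenzyl)prop-2-enal
Conditions: 37% aq. HCHO, pyrrolidine (10 mol %), EtCO2H (10 mol %), i-PrOH, 45 °C
Reagents that add atoms: formaldehyde, C=O
Why: Enamine formation with pyrrolidine, Mannich addition to formaldehyde and β-elimination of the amine give the 2-substituted acrolein (organocatalytic α-methylenation of an aldehyde); the aldehyde has a single enolisable position.

Step 7
Reactants: 11 2-(4-methoxybenzyl)prop-2-enal
Product: 12 1-(4,4-dibromo-2-methylidenebut-3-en-1-yl)-4-methoxybenzene
Conditions: CBr4 (2 equiv), PPh3 (4 equiv), CH2Cl2, 0 °C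
Reagents that add atoms: carbon tetrabromide, BrC(Br)(Br)Br
Why: The ylide Ph3P=CBr2 formed from CBr4 and PPh3 olefinates the aldehyde (Ramirez dibromo-olefination, the first half of the Corey–Fuchs sequence); the 1,1-disubstituted alkene does not take part.

Step 8
Reactants: 12 1-(4,4-dibromo-2-methylidenebut-3-en-1-yl)-4-methoxybenzene
Product: 15 triisopropyl{[3-(4-methoxybenzyl)but-3-en-1-yn-1-yl]oxy}silane, via lithium acetylide 13 (not isolated), via lithium ynolate 14 (not isolated)
Conditions: n-BuLi (2.1 equiv), THF, −78 °C; LiOOt-Bu (from t-BuOOH and LiN(SiMe3)2), −78 to 0 °C; i-Pr3SiOTf (1.5 equiv), −78 °C to rt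
Reagents that add atoms: n-butyllithium, [Li]CCCC (lithium in 13 and 14 only); tert-butyl hydroperoxide, CC(C)(C)OO; triisopropylsilyl trifluoromethanesulfonate, CC(C)[Si](OS(=O)(=O)C(F)(F)F)(C(C)C)C(C)C
Why: Bromine–lithium exchange, Fritsch–Buttenberg–Wiechell rearrangement and deprotonation give acetylide 13 (second half of Corey–Fuchs), whose carbanion attacks the peroxide oxygen of LiOOt-Bu and expels tert-butoxide to give ynolate 14. The bulky silyl triflate silylates the ynolate on oxygen; this acetylide-oxidation route to triisopropylsiloxyalkynes is established, and butyl bromide and LiBr from the first stage should be spectators at these temperatures.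

Step 9
Reactants: 9 2-diazo-1-(6,6-dimethyl-5,6-dihydro-4H-pyran-2-yl)ethan-1-one (1.0 equiv); 15 triisopropyl{[3-(4-methoxybenzyl)but-3-en-1-yn-1-yl]oxy}silane (1.2 equiv)
Product: 20 6-[3-(4-methoxyphenyl)prop-1-en-2-yl]-2,2-dimethyl-7-(triisopropylsilyloxy)chroman-5-ol, via vinylketene 16 (not isolated), via cyclobutenone 17 (not isolated), via dienylketene 18 (not isolated), via cyclohexadienone 19 (not isolated)
Conditions: hν (medium-pressure Hg lamp, Pyrex filter, λ > 300 nm), degassed ClCH2CH2Cl (0.3 M), rt; then 80 °C
Reagents that add atoms: none
Why: Excitation of the diazoketone expels N2 and the dihydropyranyl group shifts to the former diazo carbon (Wolff rearrangement, bond C8–C8a) to give vinylketene 16. The alkyne carbon of 15 remote from oxygen, its nucleophilic position, attacks the ketene carbonyl carbon, and the resulting enolate/oxocarbenium pair collapses to cyclobutenone 17 (formal [2+2], bonds C5–C6 and C7–C8). At 80 °C ring strain drives conrotatory 4π opening to dienylketene 18, and thermal disrotatory 6π electrocyclisation (bond C4a–C5) closes the six-membered carbocycle as dienone 19, which tautomerises to phenol 20; this electrocyclic closure is the one ring-forming event kept in the product. The closest known reaction type is the photochemical Danheiser benzannulation of α,β-unsaturated and heteroaryl diazomethyl ketones with siloxyalkynes, and heteroaryl cases such as furyl diazoketones are the nearest model for the enol ether used here. No stereocentre is formed in 20, and those of 17 and 19 are transient. The step needs regioselectivity in the [2+2] and chemoselectivity for the alkyne over the methylidene group: both follow from the polarisation of the ynol ether, which makes the alkyne far more nucleophilic than the alkene and fixes the oxygen-bearing carbon next to C8, so that the side chain lands at C6 between the free C5 hydroxyl and the C7 silyl ether. The Pyrex filter keeps short-wavelength light from the anisole and enyne chromophores, and the methylidene group is cross-conjugated in 18, so it cannot enter a competing 6π closure.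

Step 10
Reactants: 20 6-[3-(4-methoxyphenyl)prop-1-en-2-yl]-2,2-dimethyl-7-(triisopropylsilyloxy)chroman-5-ol
Product: 21 triisopropyl({5-methoxy-6-[3-(4-methoxyphenyl)prop-1-en-2-yl]-2,2-dimethylchroman-7-yl}oxy)silane
Conditions: MeI (3 equiv), K2CO3 (2 equiv), acetone, 50 °C
Reagents that add atoms: iodomethane, CI
Why: The C5 hydroxyl is the only acidic group and its phenoxide is alkylated by MeI (Williamson ether synthesis); the anhydrous mild base should leave the aryl triisopropylsilyl ether intact, and the meta relation of O5 and O7 rules out intramolecular silyl migration.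

Step 11
Reactants: 21 triisopropyl({5-methoxy-6-[3-(4-methoxyphenyl)prop-1-en-2-yl]-2,2-dimethylchroman-7-yl}oxy)silane
Product: 22 1-[5-methoxy-2,2-dimethyl-7-(triisopropylsilyloxy)chroman-6-yl]-2-(4-methoxyphenyl)ethan-1-one
Conditions: OsO4 (5 mol %), NaIO4 (4 equiv), 2,6-lutidine (2 equiv), dioxane/H2O 3:1, rt
Reagents that add atoms: osmium tetroxide, O=[Os](=O)(=O)=O; sodium periodate, [Na+].[O-]I(=O)(=O)=O
Why: Osmylation of the only alkene and periodate cleavage of the resulting diol give the aryl benzyl ketone and formaldehyde (Lemieux–Johnson oxidation, with 2,6-lutidine to suppress side oxidation); the chroman ring is still saturated, so no second olefin competes.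

Step 12
Reactants: 22 1-[5-methoxy-2,2-dimethyl-7-(triisopropylsilyloxy)chroman-6-yl]-2-(4-methoxyphenyl)ethan-1-one
Product: 23 1-[5-methoxy-2,2-dimethyl-7-(triisopropylsilyloxy)-2H-chromen-6-yl]-2-(4-methoxyphenyl)ethan-1-one
Conditions: DDQ (1.5 equiv), anhydrous benzene, reflux
Reagents that add atoms: none
Why: DDQ abstracts hydride from C4, whose cation is stabilised by the oxygens at C5 and C8a (ortho to C4a) and at C7 (para), and loss of a C3 proton gives the 2H-chromene (quinone dehydrogenation of a 2,2-dimethylchroman); the quaternary C2 prevents further oxidation of the pyran ring.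

Step 13
Reactants: 23 1-[5-methoxy-2,2-dimethyl-7-(triisopropylsilyloxy)-2H-chromen-6-yl]-2-(4-methoxyphenyl)ethan-1-one
Product: 24 1-(7-hydroxy-5-methoxy-2,2-dimethyl-2H-chromen-6-yl)-2-(4-methoxyphenyl)ethan-1-one
Conditions: Bu4NF (1.2 equiv), AcOH (1.2 equiv), THF, 0 °C
Reagents that add atoms: none
Why: Fluoride attacks silicon and releases the phenoxide, which the acetic acid buffer protonates (fluoride cleavage of an aryl silyl ether); the buffered medium spares the chromene and the enolisable ketone, and the free C7 hydroxyl hydrogen-bonds to the carbonyl group.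

## Compound list

1 | methyl 5-oxohexanoate | COC(=O)CCCC(C)=O | starting material
2 | methyl 5-hydroxy-5-methylhexanoate | COC(=O)CCCC(C)(C)O | intermediate
3 | 6,6-dimethyltetrahydro-2H-pyran-2-one | CC1(C)CCCC(=O)O1 | intermediate
4 | 6,6-dimethyltetrahydro-2H-pyran-2-ol (racemic) | CC1(C)CCCC(O)O1 | intermediate
5 | 2,2-dimethyl-3,4-dihydro-2H-pyran | CC1(C)CCC=CO1 | intermediate
6 | (6,6-dimethyl-5,6-dihydro-4H-pyran-2-yl)lithium | [Li]C1=CCCC(C)(C)O1 | intermediate
7 | 1-(6,6-dimethyl-5,6-dihydro-4H-pyran-2-yl)ethan-1-one | CC(=O)C1=CCCC(C)(C)O1 | intermediate
8 | 1-(6,6-dimethyl-5,6-dihydro-4H-pyran-2-yl)-4,4,4-trifluorobutane-1,3-dione | O=C(CC(=O)C(F)(F)F)C1=CCCC(C)(C)O1 | intermediate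
9 | 2-diazo-1-(6,6-dimethyl-5,6-dihydro-4H-pyran-2-yl)ethan-1-one | [N-]=[N+]=CC(=O)C1=CCCC(C)(C)O1 | intermediate
10 | 3-(4-methoxyphenyl)propanal | COc1ccc(CCC=O)cc1 | starting material
11 | 2-(4-methoxybenzyl)prop-2-enal | C=C(Cc1ccc(OC)cc1)C=O | intermediate
12 | 1-(4,4-dibromo-2-methylidenebut-3-en-1-yl)-4-methoxybenzene | C=C(Cc1ccc(OC)cc1)C=C(Br)Br | intermediate
13 | [3-(4-methoxybenzyl)but-3-en-1-yn-1-yl]lithium | [Li]C#CC(=C)Cc1ccc(OC)cc1 | intermediate
14 | lithium 3-(4-methoxybenzyl)but-3-en-1-yn-1-olate | [Li+].[O-]C#CC(=C)Cc1ccc(OC)cc1 | intermediate
15 | triisopropyl{[3-(4-methoxybenzyl)but-3-en-1-yn-1-yl]oxy}silane | C=C(Cc1ccc(OC)cc1)C#CO[Si](C(C)C)(C(C)C)C(C)C | intermediate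
16 | 2-(6,6-dimethyl-5,6-dihydro-4H-pyran-2-yl)ethen-1-one (vinylketene) | O=C=CC1=CCCC(C)(C)O1 | intermediate
17 | 4-(6,6-dimethyl-5,6-dihydro-4H-pyran-2-yl)-2-[3-(4-methoxyphenyl)prop-1-en-2-yl]-3-(triisopropylsilyloxy)cyclobut-2-en-1-one (racemic) | O=C1C(C(=C)Cc2ccc(OC)cc2)=C(O[Si](C(C)C)(C(C)C)C(C)C)C1C1=CCCC(C)(C)O1 | intermediate
18 | (3E)-4-(6,6-dimethyl-5,6-dihydro-4H-pyran-2-yl)-2-[3-(4-methoxyphenyl)prop-1-en-2-yl]-3-(triisopropylsilyloxy)buta-1,3-dien-1-one (dihydropyranyl group cis to the ketene carbon) | O=C=C(C(=C)Cc1ccc(OC)cc1)/C(O[Si](C(C)C)(C(C)C)C(C)C)=C\C1=CCCC(C)(C)O1 | intermediate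
19 | 6-[3-(4-methoxyphenyl)prop-1-en-2-yl]-2,2-dimethyl-7-(triisopropylsilyloxy)-2,3,4,4a-tetrahydro-5H-chromen-5-one (racemic) | O=C1C(C(=C)Cc2ccc(OC)cc2)=C(O[Si](C(C)C)(C(C)C)C(C)C)C=C2OC(C)(C)CCC12 | intermediate
20 | 6-[3-(4-methoxyphenyl)prop-1-en-2-yl]-2,2-dimethyl-7-(triisopropylsilyloxy)chroman-5-ol | C=C(Cc1ccc(OC)cc1)c1c(O)c2CCC(C)(C)Oc2cc1O[Si](C(C)C)(C(C)C)C(C)C | intermediate
21 | triisopropyl({5-methoxy-6-[3-(4-methoxyphenyl)prop-1-en-2-yl]-2,2-dimethylchroman-7-yl}oxy)silane | C=C(Cc1ccc(OC)cc1)c1c(OC)c2CCC(C)(C)Oc2cc1O[Si](C(C)C)(C(C)C)C(C)C | intermediate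
22 | 1-[5-methoxy-2,2-dimethyl-7-(triisopropylsilyloxy)chroman-6-yl]-2-(4-methoxyphenyl)ethan-1-one | COc1ccc(CC(=O)c2c(OC)c3CCC(C)(C)Oc3cc2O[Si](C(C)C)(C(C)C)C(C)C)cc1 | intermediate
23 | 1-[5-methoxy-2,2-dimethyl-7-(triisopropylsilyloxy)-2H-chromen-6-yl]-2-(4-methoxyphenyl)ethan-1-one | COc1ccc(CC(=O)c2c(OC)c3C=CC(C)(C)Oc3cc2O[Si](C(C)C)(C(C)C)C(C)C)cc1 | intermediate
24 | 1-(7-hydroxy-5-methoxy-2,2-dimethyl-2H-chromen-6-yl)-2-(4-methoxyphenyl)ethan-1-one | COc1ccc(CC(=O)c2c(O)cc3c(c2OC)C=CC(C)(C)O3)cc1 | target

## Step count and risk

Total step count: 13 (steps 1–5 for the diazoketone, steps 6–8 for the siloxyalkyne, step 9 for the union, steps 10–13 for the end game).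
Longest linear sequence: 10 steps (steps 1–5 and 9–13, from keto ester 1).

**Step 9 (key step).** The most likely failure is loss of material in the photochemical stage: light-induced decomposition or oligomerisation of the conjugated siloxy enyne, or incomplete capture of the short-lived alkoxyvinylketene, which can dimerise or acylate the product phenol. The fallback generates the same ketene without light. It sets out from lactone 3 and rejoins the route at 20 through the numbered intermediates 16 and 17. Addition of the lithium enolate of ethyl acetate (EtOAc, LiN(i-Pr)2, THF, −78 °C) to 3 should give racemic ethyl 2-(2-hydroxy-6,6-dimethyltetrahydro-2H-pyran-2-yl)acetate F1. Dehydration of F1 (MsCl, Et3N) should give ethyl 2-(6,6-dimethyltetrahydro-2H-pyran-2-ylidene)acetate F2 as a mixture of alkene isomers, either of which serves. Saponification of F2 (LiOH, aq. THF) gives 2-(6,6-dimethyltetrahydro-2H-pyran-2-ylidene)acetic acid F3, and treating F3 with oxalyl chloride and catalytic DMF gives 2-(6,6-dimethyltetrahydro-2H-pyran-2-ylidene)acetyl chloride F4. Slow addition of Et3N to F4 and 15 in toluene should produce ketene 16 by 1,4-dehydrochlorination (removal of a ring CH2 proton), the known way to make vinylketenes from unsaturated acid chlorides. Cycloaddition to 17 and heating then lead to 20.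

**Step 8.** Oxygen transfer to the acetylide may be incomplete in the presence of the by-products of the bromine–lithium exchange, and the conjugated ynolate may oligomerise or be silylated on carbon. The fallback reaches ynolate 14 from an ester and not from an acetylide. It sets out from enal 11 and rejoins at 15. Pinnick oxidation (NaClO2, NaH2PO4, 2-methyl-2-butene) gives 2-(4-methoxybenzyl)acrylic acid F5, and esterification of F5 (MeI, K2CO3, DMF) gives methyl 2-(4-methoxybenzyl)acrylate F6. Treating F6 under Kowalski ynolate conditions (dibromomethyllithium from CH2Br2 and lithium 2,2,6,6-tetramethylpiperidide at −78 °C, then n-BuLi with warming) should give 14, which is silylated with i-Pr3SiCl to 15. The weak point of this reserve is conjugate addition of the carbenoid to the unhindered acrylate F6, which is why it is not the first choice.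

**Step 3.** The enol ether 5 is volatile and acid-sensitive, so evaporative loss and hydration or oligomerisation during isolation are the likely problems. The fallback avoids 5 altogether (it replaces steps 2–4). It sets out from lactone 3 and rejoins at ketone 7. Enolisation and O-phosphorylation (KN(SiMe3)2, (PhO)2P(O)Cl, THF/HMPA, −78 °C) give 6,6-dimethyl-5,6-dihydro-4H-pyran-2-yl diphenyl phosphate F7. Stille coupling of F7 with tributyl(1-ethoxyvinyl)stannane (Pd(PPh3)4, LiCl, THF, reflux) gives 6-(1-ethoxyethenyl)-2,2-dimethyl-3,4-dihydro-2H-pyran F8. Brief treatment of F8 with dilute HCl in THF at 0 °C should hydrolyse the acyclic enol ether first and give 7.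

**Step 11.** The alkene is flanked by two ortho oxygen substituents and twisted out of the arene plane, so osmylation may be slow, and prolonged exposure invites oxidation elsewhere in the electron-rich molecule. The fallback changes the oxidant and the intermediate. It sets out from 21 and rejoins at 22. Epoxidation with dimethyldioxirane (acetone, 0 °C) gives racemic triisopropyl({5-methoxy-6-[2-(4-methoxybenzyl)oxiran-2-yl]-2,2-dimethylchroman-7-yl}oxy)silane F9. Periodic acid (H5IO6, aq. THF) then opens and cleaves the epoxide of F9 to ketone 22 and formaldehyde.

**Step 12.** Hydride abstraction may occur at the wrong position, namely the CH2 between the ketone and the anisyl ring, or the acyl group may slow abstraction at C4 so that the reaction stalls. The fallback changes the order and thereby the mechanism. It sets out from 22 and rejoins at target 24. Desilylation first (Bu4NF, AcOH, THF, 0 °C) gives 1-(7-hydroxy-5-methoxy-2,2-dimethylchroman-6-yl)-2-(4-methoxyphenyl)ethan-1-one F10. The free hydroxyl of F10, para to C4a, should then let DDQ (benzene, reflux) dehydrogenate F10 through a para-quinone methide, a pathway known for 7-hydroxy-2,2-dimethylchromans, giving 24 directly.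

## Further compounds

F1 | step 9 | ethyl 2-(2-hydroxy-6,6-dimethyltetrahydro-2H-pyran-2-yl)acetate (racemic) | CCOC(=O)CC1(O)CCCC(C)(C)O1
F2 | step 9 | ethyl 2-(6,6-dimethyltetrahydro-2H-pyran-2-ylidene)acetate (mixture of alkene isomers) | CCOC(=O)C=C1CCCC(C)(C)O1
F3 | step 9 | 2-(6,6-dimethyltetrahydro-2H-pyran-2-ylidene)acetic acid (mixture of alkene isomers) | OC(=O)C=C1CCCC(C)(C)O1
F4 | step 9 | 2-(6,6-dimethyltetrahydro-2H-pyran-2-ylidene)acetyl chloride (mixture of alkene isomers) | ClC(=O)C=C1CCCC(C)(C)O1
F5 | step 8 | 2-(4-methoxybenzyl)acrylic acid | C=C(Cc1ccc(OC)cc1)C(=O)O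
F6 | step 8 | methyl 2-(4-methoxybenzyl)acrylate | C=C(Cc1ccc(OC)cc1)C(=O)OC
F7 | step 3 | 6,6-dimethyl-5,6-dihydro-4H-pyran-2-yl diphenyl phosphate | O=P(Oc1ccccc1)(Oc1ccccc1)OC1=CCCC(C)(C)O1
F8 | step 3 | 6-(1-ethoxyethenyl)-2,2-dimethyl-3,4-dihydro-2H-pyran | CCOC(=C)C1=CCCC(C)(C)O1
F9 | step 11 | triisopropyl({5-methoxy-6-[2-(4-methoxybenzyl)oxiran-2-yl]-2,2-dimethylchroman-7-yl}oxy)silane (racemic) | COc1ccc(CC4(CO4)c2c(OC)c3CCC(C)(C)Oc3cc2O[Si](C(C)C)(C(C)C)C(C)C)cc1
F10 | step 12 | 1-(7-hydroxy-5-methoxy-2,2-dimethylchroman-6-yl)-2-(4-methoxyphenyl)ethan-1-one | COc1ccc(CC(=O)c2c(O)cc3OC(C)(C)CCc3c2OC)cc1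
A1 | alternative 1 | methyl 5-methoxy-7-(methoxymethoxy)-6-[2-(4-methoxyphenyl)acetyl]-2,2-dimethyl-2H-chromene-8-carboxylate | COC(=O)c1c(OCOC)c(C(=O)Cc2ccc(OC)cc2)c(OC)c2C=CC(C)(C)Oc12
A2 | alternative 1 | methyl 6-iodo-5-methoxy-7-(methoxymethoxy)-2,2-dimethyl-2H-chromene-8-carboxylate | COC(=O)c1c(OCOC)c(I)c(OC)c2C=CC(C)(C)Oc12
A3 | alternative 1 | (4-methoxybenzyl)zinc chloride | COc1ccc(C[Zn]Cl)cc1
A4 | alternative 2 | methyl 7-hydroxy-5-methoxy-6-[2-(4-methoxyphenyl)acetyl]-2,2-dimethyl-2H-chromene-8-carboxylate | COC(=O)c1c(O)c(C(=O)Cc2ccc(OC)cc2)c(OC)c2C=CC(C)(C)Oc12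
A5 | alternative 2 | methyl 3-formyl-2,6-dihydroxy-4-methoxy-5-[2-(4-methoxyphenyl)acetyl]benzoate | COC(=O)c1c(O)c(C(=O)Cc2ccc(OC)cc2)c(OC)c(C=O)c1O
A6 | alternative 2 | (2-methylprop-1-en-1-yl)boronic acid | CC(C)=CB(O)O
A7 | alternative 3 | 1-(7-hydroxy-5-methoxy-2,2-dimethylchroman-6-yl)-2-(4-methoxyphenyl)ethan-1-one | COc1ccc(CC(=O)c2c(O)cc3OC(C)(C)CCc3c2OC)cc1
A8 | alternative 3 | tert-butyl{[2-(6,6-dimethyl-5,6-dihydro-4H-pyran-2-yl)-1-methoxyethenyl]oxy}dimethylsilane | COC(O[Si](C)(C)C(C)(C)C)=CC1=CCCC(C)(C)O1
A9 | alternative 3 | 4-methoxy-1-(4-methoxyphenyl)but-3-yn-2-one | COC#CC(=O)Cc1ccc(OC)cc1
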